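**Plan**
- Retrosynthesis: after removal of the benzyl and silyl groups, bottom ring C is cut at O1–C2 (back to a trans-epoxide), and bottom ring A itself is then cut at C8a–C4a and C5–C6.
- Enabling feature: bottom ring A is a phloroglucinol ring with oxygens on C5, C7 and C8a, the middle unit on C6 and the C4 methylene on C4a. A 2-substituted 3-alkoxycyclobutenone (supplying C6, C7, C8, C8a) and a silyloxyalkyne (supplying C4a, C5) give exactly this pattern, with C8a as the only free phenol.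
- Further cuts: the cyclobutenone into ketene and a C4 ynol ether; the ynol ether at middle C4–C(sp) into the dimer C4 cation and a stannyl ynol ether; the dimer at top C4–middle C8.
- Forward order: benzylated epicatechin, 4β→8 dimer, C4 activation and galloylation, C4 alkynylation, four-membered ring, bottom ring A (benzannulation), bottom ring C (6-endo epoxide opening), desilylation and hydrogenolysis.
- Stereochemistry: C2 and C3 of the top and middle units come from (−)-epicatechin; both C4 centres arise by attack on a C4 cation anti to the 3-oxygen (4β); bottom C2 and C3 come from a Shi epoxidation of an E-alkene, with inversion at C2 in the pyran closure.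

Key step: step 14

Remark: the target is read from its SMILES as (−)-epicatechin 3-O-gallate-(4β→8)-(−)-epicatechin 3-O-gallate-(4β→6)-(+)-catechin; flavan numbering is used within each unit (top, middle, bottom), and ketene is taken as a gas stream from an acetone-pyrolysis generator.

**Route**

Step 1
Reactants: 1 (−)-epicatechin
Product: 2 5,7,3',4'-tetra-O-benzyl-(−)-epicatechin
Conditions: BnBr (4.4 equiv), K2CO3, DMF, 0 °C → rt
Reagents that add atoms: benzyl bromide, BrCc1ccccc1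
Why: Williamson ether synthesis in which K2CO3 deprotonates only the four phenols, so the secondary 3-OH stays free and the mild, cold conditions should avoid base-induced epimerisation at C2.

Step 2
Reactants: 2 5,7,3',4'-tetra-O-benzyl-(−)-epicatechin
Product: 3 4β-(2-ethoxyethoxy)-5,7,3',4'-tetra-O-benzylepicatechin (2,3-cis, 3,4-trans)
Conditions: DDQ (2 equiv), HOCH2CH2OEt (5 equiv), CH2Cl2, rt
Reagents that add atoms: 2-ethoxyethanol, CCOCCO
Why: DDQ benzylic oxidation, in which hydride abstraction from C4 gives the cation stabilised by the 5,7-dibenzyloxy ring and the alcohol captures it anti to the 3-OH; the new centre is lost again in step 3, so its configuration is immaterial.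

Step 3
Reactants: 3 4β-(2-ethoxyethoxy)-5,7,3',4'-tetra-O-benzylepicatechin; 2 5,7,3',4'-tetra-O-benzyl-(−)-epicatechin (4 equiv, excess recovered)
Product: 4 5,7,3',4'-tetra-O-benzylepicatechin-(4β→8)-5,7,3',4'-tetra-O-benzylepicatechin (octa-O-benzyl procyanidin B2)
Conditions: Me3SiOTf (0.1 equiv), CH2Cl2, −78 °C
Reagents that add atoms: none
Why: Lewis-acid-catalysed Friedel–Crafts-type arylation of the flavan-4-yl cation, in which the most nucleophilic position C8 of excess 2 attacks from the β face, anti to the 3-oxygen and the 2-aryl group of the 2,3-cis unit, which sets top C4 as 4β while the excess of 2 suppresses self-condensation of 3.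

Step 4
Reactants: 4 octa-O-benzyl procyanidin B2
Product: 5 octa-O-benzyl procyanidin B2 carrying a 4β-(2-ethoxyethoxy) group on the lower (future middle) unit
Conditions: DDQ (2 equiv), HOCH2CH2OEt (5 equiv), CH2Cl2, rt
Reagents that add atoms: 2-ethoxyethanol, CCOCCO
Why: the same DDQ benzylic oxidation, directed to the only unhindered electron-rich benzylic CH2 (C4 of the lower unit), since the interflavan methine is shielded by its two doubly ortho-substituted aryl groups; the ether formed serves only as a leaving group.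

Step 5
Reactants: 5 lower-unit 4β-(2-ethoxyethoxy) octa-O-benzyl procyanidin B2; 6 3,4,5-tris(benzyloxy)benzoic acid (4 equiv)
Product: 7 perbenzylated top–middle dimer: bis-3-O-[3,4,5-tris(benzyloxy)benzoyl] ester of 5, with the 4β-(2-ethoxyethoxy) group on the middle unit
Conditions: DCC, DMAP, CH2Cl2, rt
Reagents that add atoms: none
Why: Steglich esterification of both secondary 3-hydroxyls, to which the C4 ether, the benzyl ethers and the interflavan bond are inert.

Step 6
Reactants: 8 benzyl alcohol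
Product: 12 tributyl(benzyloxyethynyl)stannane, via potassium benzyloxide 9 (not isolated), via benzyl (E)-1,2-dichlorovinyl ether 10 (not isolated), via lithium benzyloxyacetylide 11 (not isolated)
Conditions: KH, THF, 0 °C; Cl2C=CHCl, rt; n-BuLi (2.3 equiv), −78 → −40 °C; Bu3SnCl, −78 → 0 °C; kept and purified cold
Reagents that add atoms: trichloroethylene, ClC=C(Cl)Cl; tributyltin chloride, CCCC[Sn](Cl)(CCCC)CCCC
Why: alkoxide addition–elimination on trichloroethylene gives the dichlorovinyl ether, n-BuLi then effects dehydrochlorination and chlorine–lithium exchange to the lithium alkoxyacetylide, and C-stannylation gives the stannyl ynol ether, which is kept cold because benzyl alkynyl ethers rearrange sigmatropically on warming.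

Step 7
Reactants: 7 perbenzylated top–middle dimer with 4β-(2-ethoxyethoxy) on the middle unit; 12 tributyl(benzyloxyethynyl)stannane (2.5 equiv)
Product: 13 perbenzylated top–middle dimer carrying a 4β-(benzyloxyethynyl) group on middle C4
Conditions: Me3SiOTf (0.3 equiv), 4 Å molecular sieves, CH2Cl2, −78 °C; Et3N quench at −78 °C
Reagents that add atoms: none
Why: Proposed new method: Me3SiOTf ionises the C4 ether with anchimeric help from the 3-O-galloyl carbonyl to a flavan-4-yl cation/cis-fused dioxolenium ion that blocks the α face; the stannyl ynol ether is attacked at its tin-bearing carbon (the carbon remote from oxygen, where the HOMO is largest, giving an α-alkoxyvinyl cation stabilised by oxygen and by the β C–Sn bond) from the open β face, and loss of Bu3Sn+ restores the triple bond, so middle C4 is set 3,4-trans (4β); the closest known reactions are the Lewis-acid ipso-substitution of alkynylstannanes by oxocarbenium and benzylic cations and the Lewis-acid C4-arylation and C4-allylation of 4-alkoxyflavans.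

Step 8
Reactants: 13 middle-C4 benzyloxyethynyl dimer
Product: 14 3-benzyloxy-2-(perbenzylated top–middle dimer-4β-yl)cyclobut-2-en-1-one
Conditions: CH2=C=O (gas stream, excess), CH2Cl2, 0 °C
Reagents that add atoms: ketene, C=C=O
Why: thermal [2+2] cycloaddition of ketene with a 1-alkoxyalkyne, in which the nucleophilic alkyne carbon (the one bearing the flavanyl group) bonds to the ketene carbonyl carbon and the oxygen-bearing carbon to CH2, giving the 2-substituted 3-alkoxycyclobutenone at a temperature at which the benzyl ynol ether does not rearrange.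

Step 9
Reactants: 15 3,4-bis(benzyloxy)benzaldehyde
Product: 16 rac-1-[3,4-bis(benzyloxy)phenyl]prop-2-en-1-ol
Conditions: CH2=CHMgBr, THF, 0 °C; aq. NH4Cl
Reagents that add atoms: vinylmagnesium bromide, C=C[Mg]Br
Why: Grignard addition to the aldehyde; the racemic carbinol centre is removed in step 10.

Step 10
Reactants: 16 rac-1-[3,4-bis(benzyloxy)phenyl]prop-2-en-1-ol
Product: 17 (E)-3-[3,4-bis(benzyloxy)phenyl]prop-2-enyl chloride
Conditions: SOCl2 (1.2 equiv), Et2O, 0 °C; used crude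
Reagents that add atoms: thionyl chloride, ClS(Cl)=O
Why: chlorination with allylic transposition (SNi′ collapse of the chlorosulfite), which delivers the conjugated, thermodynamically favoured (E)-cinnamyl chloride.

Step 11
Reactants: 17 (E)-3-[3,4-bis(benzyloxy)phenyl]prop-2-enyl chloride
Product: 18 (E)-5-[3,4-bis(benzyloxy)phenyl]pent-4-en-1-yne
Conditions: HC≡CMgBr (3 equiv), CuCl (0.1 equiv), THF, 0 → 45 °C
Reagents that add atoms: ethynylmagnesium bromide, C#C[Mg]Br
Why: copper-catalysed allyl–alkynyl coupling of an alkynyl Grignard reagent with an allylic chloride, which should occur at the primary carbon and keep the conjugated E-alkene.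

Step 12
Reactants: 18 (E)-5-[3,4-bis(benzyloxy)phenyl]pent-4-en-1-yne
Product: 19 (2S,3S)-2-[3,4-bis(benzyloxy)phenyl]-3-(prop-2-ynyl)oxirane
Conditions: L-fructose-derived Shi ketone (0.3 equiv), KHSO5 (as Oxone), K2CO3, Bu4NHSO4, MeCN/CH2(OMe)2, aq. Na2B4O7–Na2EDTA buffer (pH 10.5), 0 °C; chromatography on Et3N-treated silica
Reagents that add atoms: potassium peroxymonosulfate, [K+].[O-]S(=O)(=O)OO
Why: Shi asymmetric epoxidation, in which the chiral dioxirane adds to the E-alkene through the spiro transition state; the L-fructose-derived ketone gives the (S,S)-trans-epoxide (the D-fructose ketone gives the (R,R) series with trans-β-alkylstyrenes), the basic buffer protects the acid-labile electron-rich aryl epoxide and the alkyne is inert to the dioxirane.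

Step 13
Reactants: 19 (2S,3S)-2-[3,4-bis(benzyloxy)phenyl]-3-(prop-2-ynyl)oxirane
Product: 22 triisopropyl({3-[(2S,3S)-3-(3,4-bis(benzyloxy)phenyl)oxiran-2-yl]prop-1-yn-1-yl}oxy)silane, via lithium acetylide 20 (not isolated), via lithium ynolate 21 (not isolated)
Conditions: LiN(SiMe3)2 (1.1 equiv), THF, −78 °C; t-BuOOLi (from t-BuOOH and LiN(SiMe3)2), −78 → 0 °C; i-Pr3SiCl, −78 °C → rt
Reagents that add atoms: tert-butyl hydroperoxide, CC(C)(C)OO; chlorotriisopropylsilane, CC(C)[Si](Cl)(C(C)C)C(C)C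
Why: oxidation of a lithium acetylide by lithium tert-butyl peroxide to the lithium ynolate followed by O-silylation with a bulky silyl chloride, a known route from terminal alkynes to silyl ynol ethers, in which the non-nucleophilic amide base and the absence of a Lewis acid should leave the epoxide intact.

Step 14
Reactants: 14 benzyloxycyclobutenone carrying the perbenzylated top–middle dimer; 22 triisopropylsilyl ynol ether bearing the trans-epoxide
Product: 27 benzannulated phenol with pendant epoxide (resorcinol monosilyl ether of bottom ring A), via vinylketene 23 (not isolated), via alkenylcyclobutenone 24 (not isolated), via dienylketene 25 (not isolated), via cyclohexadienone 26 (not isolated)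
Conditions: toluene (0.3 M), ynol ether in slight excess, 80 °C then 110 °C, argon, base-washed glassware
Reagents that add atoms: none
Why: Heating opens cyclobutenone 14 by four-electron electrocyclic ring opening to vinylketene 23, whose ketene C=C adds silyloxyalkyne 22 in a [2+2] cycloaddition (new bonds C8a–C4a and C5–C6 of the bottom unit) to give alkenylcyclobutenone 24, which opens again to dienylketene 25, closes by six-electron electrocyclisation to cyclohexadienone 26 and tautomerises to phenol 27, so that the cascade is an addition followed by isomerisations in which every atom of both partners is kept. The closest known reaction is the Danheiser benzannulation of cyclobutenones with trialkylsilyloxyalkynes, which gives resorcinol monosilyl ethers. Ring A (six-membered, carbocyclic) closes in the disrotatory six-electron electrocyclisation of the dienylketene between the ketene carbon (C8a) and the terminal methylene (C8), after both intermolecular bonds have been made in the [2+2] event. No stereocentre is created (the quaternary carbon of 24 becomes trigonal again on ring opening), and the neutral thermal conditions should leave the epoxide, the esters and both 4β centres untouched. The one selectivity required is the regiochemistry of the [2+2] step, secured by the polarity of the ynol ether: its nucleophilic carbon, remote from oxygen, bonds to the ketene carbonyl carbon and its oxygen-bearing carbon to the flavanyl-bearing ketene carbon. The middle unit can therefore only stand on C6, between the benzyloxy carbon C7 and the silyloxy carbon C5, and the only free oxygen is the one on C8a, next to the epoxide-bearing side chain.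

Step 15
Reactants: 27 benzannulated phenol with pendant epoxide
Product: 28 perbenzylated epicatechin 3-O-gallate-(4β→8)-epicatechin 3-O-gallate-(4β→6)-catechin with bottom 5-O-triisopropylsilyl, 7-O-benzyl, 3',4'-di-O-benzyl and free bottom 3-OH
Conditions: camphorsulfonic acid (0.1 equiv), CH2Cl2, −20 → 0 °C
Reagents that add atoms: none
Why: acid-catalysed intramolecular epoxide opening (6-endo-tet) by the only free phenol, in which the benzylic carbon activated by the 3,4-dibenzyloxyphenyl group is attacked with inversion, so the (S,S)-epoxide gives the 2,3-trans (2R,3S) catechin ring C, C3 keeps its configuration and the diequatorial trans product is also the thermodynamically preferred one.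

Step 16
Reactants: 28 bottom 5-O-silyl protected trimer
Product: 29 protected trimer with free bottom 5-OH and 3-OH (seventeen benzyl ethers retained)
Conditions: Bu4NF, AcOH (1:1), THF, 0 °C
Reagents that add atoms: none
Why: fluoride-mediated cleavage of the aryl silyl ether, with acetic acid buffering to keep the gallate esters and the flavan units from base-induced damage.

Step 17
Reactants: 29 heptadeca-O-benzyl trimer
Product: 30 epicatechin 3-O-gallate-(4β→8)-epicatechin 3-O-gallate-(4β→6)-catechin (CNP0154615.1)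
Conditions: H2 (1 atm), Pd(OH)2/C, THF/MeOH/H2O, rt
Reagents that add atoms: none
Why: catalytic hydrogenolysis of all seventeen benzyl ethers under neutral conditions, which should leave the esters, the interflavan bonds and all eight stereocentres untouched.

**Compound list**

1 | (−)-epicatechin, (2R,3R)-2-(3,4-dihydroxyphenyl)chromane-3,5,7-triol | O[C@@H]1Cc2c(O)cc(O)cc2O[C@@H]1c1ccc(O)c(O)c1 | starting material

2 | 5,7,3',4'-tetra-O-benzyl-(−)-epicatechin | O[C@@H]1Cc2c(OCc9ccccc9)cc(OCc9ccccc9)cc2O[C@@H]1c1ccc(OCc9ccccc9)c(OCc9ccccc9)c1 | intermediate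

3 | 4β-(2-ethoxyethoxy)-5,7,3',4'-tetra-O-benzylepicatechin (2,3-cis, 3,4-trans) | O[C@@H]1[C@@H](OCCOCC)c2c(OCc9ccccc9)cc(OCc9ccccc9)cc2O[C@@H]1c1ccc(OCc9ccccc9)c(OCc9ccccc9)c1 | intermediate

4 | octa-O-benzyl procyanidin B2, tetra-O-benzylepicatechin-(4β→8)-tetra-O-benzylepicatechin | O[C@@H]1[C@@H](c2c(OCc9ccccc9)cc(OCc9ccccc9)c3c2O[C@H](c2ccc(OCc9ccccc9)c(OCc9ccccc9)c2)[C@H](O)C3)c2c(OCc9ccccc9)cc(OCc9ccccc9)cc2O[C@@H]1c1ccc(OCc9ccccc9)c(OCc9ccccc9)c1 | intermediate

5 | octa-O-benzyl procyanidin B2 with 4β-(2-ethoxyethoxy) on the lower unit | O[C@@H]1[C@@H](c2c(OCc9ccccc9)cc(OCc9ccccc9)c3c2O[C@H](c2ccc(OCc9ccccc9)c(OCc9ccccc9)c2)[C@H](O)[C@H]3OCCOCC)c2c(OCc9ccccc9)cc(OCc9ccccc9)cc2O[C@@H]1c1ccc(OCc9ccccc9)c(OCc9ccccc9)c1 | intermediate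

6 | 3,4,5-tris(benzyloxy)benzoic acid | OC(=O)c1cc(OCc9ccccc9)c(OCc9ccccc9)c(OCc9ccccc9)c1 | starting material

7 | perbenzylated top–middle dimer: both 3-O-[3,4,5-tris(benzyloxy)benzoyl] esters, 4β-(2-ethoxyethoxy) on the middle unit | O=C(c7cc(OCc9ccccc9)c(OCc9ccccc9)c(OCc9ccccc9)c7)O[C@@H]1[C@@H](c2c(OCc9ccccc9)cc(OCc9ccccc9)c3c2O[C@H](c2ccc(OCc9ccccc9)c(OCc9ccccc9)c2)[C@H](OC(=O)c7cc(OCc9ccccc9)c(OCc9ccccc9)c(OCc9ccccc9)c7)[C@H]3OCCOCC)c2c(OCc9ccccc9)cc(OCc9ccccc9)cc2O[C@@H]1c1ccc(OCc9ccccc9)c(OCc9ccccc9)c1 | intermediate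

8 | benzyl alcohol | OCc1ccccc1 | starting material

9 | potassium benzyloxide | [K+].[O-]Cc1ccccc1 | intermediate

10 | benzyl (E)-1,2-dichlorovinyl ether | Cl/C=C(/Cl)OCc1ccccc1 | intermediate

11 | lithium benzyloxyacetylide | [Li+].[C-]#COCc1ccccc1 | intermediate

12 | tributyl(benzyloxyethynyl)stannane | CCCC[Sn](CCCC)(CCCC)C#COCc1ccccc1 | intermediate

13 | perbenzylated top–middle dimer with 4β-(benzyloxyethynyl) on middle C4 | O=C(c7cc(OCc9ccccc9)c(OCc9ccccc9)c(OCc9ccccc9)c7)O[C@@H]1[C@@H](c2c(OCc9ccccc9)cc(OCc9ccccc9)c3c2O[C@H](c2ccc(OCc9ccccc9)c(OCc9ccccc9)c2)[C@H](OC(=O)c7cc(OCc9ccccc9)c(OCc9ccccc9)c(OCc9ccccc9)c7)[C@H]3C#COCc9ccccc9)c2c(OCc9ccccc9)cc(OCc9ccccc9)cc2O[C@@H]1c1ccc(OCc9ccccc9)c(OCc9ccccc9)c1 | intermediate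

14 | 3-benzyloxy-2-(perbenzylated top–middle dimer-4β-yl)cyclobut-2-en-1-one | O=C(c7cc(OCc9ccccc9)c(OCc9ccccc9)c(OCc9ccccc9)c7)O[C@@H]1[C@@H](c2c(OCc9ccccc9)cc(OCc9ccccc9)c3c2O[C@H](c2ccc(OCc9ccccc9)c(OCc9ccccc9)c2)[C@H](OC(=O)c7cc(OCc9ccccc9)c(OCc9ccccc9)c(OCc9ccccc9)c7)[C@H]3C4=C(OCc9ccccc9)CC4=O)c2c(OCc9ccccc9)cc(OCc9ccccc9)cc2O[C@@H]1c1ccc(OCc9ccccc9)c(OCc9ccccc9)c1 | intermediate

15 | 3,4-bis(benzyloxy)benzaldehyde | O=Cc1ccc(OCc9ccccc9)c(OCc9ccccc9)c1 | starting material

16 | rac-1-[3,4-bis(benzyloxy)phenyl]prop-2-en-1-ol | C=CC(O)c1ccc(OCc9ccccc9)c(OCc9ccccc9)c1 | intermediate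

17 | (E)-3-[3,4-bis(benzyloxy)phenyl]prop-2-enyl chloride | ClC/C=C/c1ccc(OCc9ccccc9)c(OCc9ccccc9)c1 | intermediate

18 | (E)-5-[3,4-bis(benzyloxy)phenyl]pent-4-en-1-yne | C#CC/C=C/c1ccc(OCc9ccccc9)c(OCc9ccccc9)c1 | intermediate

19 | (2S,3S)-2-[3,4-bis(benzyloxy)phenyl]-3-(prop-2-ynyl)oxirane | C#CC[C@@H]1O[C@H]1c1ccc(OCc9ccccc9)c(OCc9ccccc9)c1 | intermediate

20 | lithium acetylide of 19 | [Li+].[C-]#CC[C@@H]1O[C@H]1c1ccc(OCc9ccccc9)c(OCc9ccccc9)c1 | intermediate

21 | lithium 3-[(2S,3S)-3-(3,4-bis(benzyloxy)phenyl)oxiran-2-yl]prop-1-yn-1-olate (ynolate) | [Li+].[O-]C#CC[C@@H]1O[C@H]1c1ccc(OCc9ccccc9)c(OCc9ccccc9)c1 | intermediate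

22 | triisopropyl({3-[(2S,3S)-3-(3,4-bis(benzyloxy)phenyl)oxiran-2-yl]prop-1-yn-1-yl}oxy)silane | CC(C)[Si](C(C)C)(C(C)C)OC#CC[C@@H]1O[C@H]1c1ccc(OCc9ccccc9)c(OCc9ccccc9)c1 | intermediate

23 | vinylketene: 3-benzyloxy-2-(dimer-4β-yl)buta-1,3-dien-1-one | O=C(c7cc(OCc9ccccc9)c(OCc9ccccc9)c(OCc9ccccc9)c7)O[C@@H]1[C@@H](c2c(OCc9ccccc9)cc(OCc9ccccc9)c3c2O[C@H](c2ccc(OCc9ccccc9)c(OCc9ccccc9)c2)[C@H](OC(=O)c7cc(OCc9ccccc9)c(OCc9ccccc9)c(OCc9ccccc9)c7)[C@H]3C(=C=O)C(OCc9ccccc9)=C)c2c(OCc9ccccc9)cc(OCc9ccccc9)cc2O[C@@H]1c1ccc(OCc9ccccc9)c(OCc9ccccc9)c1 | intermediate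

24 | alkenylcyclobutenone: 4-(1-benzyloxyvinyl)-4-(dimer-4β-yl)-2-(epoxyalkyl)-3-(triisopropylsilyloxy)cyclobut-2-en-1-one, ring C4 unassigned (both epimers) | O=C(c7cc(OCc9ccccc9)c(OCc9ccccc9)c(OCc9ccccc9)c7)O[C@@H]1[C@@H](c2c(OCc9ccccc9)cc(OCc9ccccc9)c3c2O[C@H](c2ccc(OCc9ccccc9)c(OCc9ccccc9)c2)[C@H](OC(=O)c7cc(OCc9ccccc9)c(OCc9ccccc9)c(OCc9ccccc9)c7)[C@H]3C4(C(OCc9ccccc9)=C)C(=O)C(C[C@@H]5O[C@H]5c5ccc(OCc9ccccc9)c(OCc9ccccc9)c5)=C4O[Si](C(C)C)(C(C)C)C(C)C)c2c(OCc9ccccc9)cc(OCc9ccccc9)cc2O[C@@H]1c1ccc(OCc9ccccc9)c(OCc9ccccc9)c1 | intermediate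

25 | dienylketene: 5-benzyloxy-4-(dimer-4β-yl)-2-(epoxyalkyl)-3-(triisopropylsilyloxy)hexa-1,3,5-trien-1-one, ketenyl and vinyl groups cis on the central alkene | O=C(c7cc(OCc9ccccc9)c(OCc9ccccc9)c(OCc9ccccc9)c7)O[C@@H]1[C@@H](c2c(OCc9ccccc9)cc(OCc9ccccc9)c3c2O[C@H](c2ccc(OCc9ccccc9)c(OCc9ccccc9)c2)[C@H](OC(=O)c7cc(OCc9ccccc9)c(OCc9ccccc9)c(OCc9ccccc9)c7)[C@H]3C(/C(OCc9ccccc9)=C)=C(/C(=C=O)C[C@@H]5O[C@H]5c5ccc(OCc9ccccc9)c(OCc9ccccc9)c5)O[Si](C(C)C)(C(C)C)C(C)C)c2c(OCc9ccccc9)cc(OCc9ccccc9)cc2O[C@@H]1c1ccc(OCc9ccccc9)c(OCc9ccccc9)c1 | intermediate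

26 | cyclohexadienone: cyclohexa-2,4-dienone keto tautomer of 27 (CH2 at the future C8) | O=C(c7cc(OCc9ccccc9)c(OCc9ccccc9)c(OCc9ccccc9)c7)O[C@@H]1[C@@H](c2c(OCc9ccccc9)cc(OCc9ccccc9)c3c2O[C@H](c2ccc(OCc9ccccc9)c(OCc9ccccc9)c2)[C@H](OC(=O)c7cc(OCc9ccccc9)c(OCc9ccccc9)c(OCc9ccccc9)c7)[C@H]3C4=C(OCc9ccccc9)CC(=O)C(C[C@@H]5O[C@H]5c5ccc(OCc9ccccc9)c(OCc9ccccc9)c5)=C4O[Si](C(C)C)(C(C)C)C(C)C)c2c(OCc9ccccc9)cc(OCc9ccccc9)cc2O[C@@H]1c1ccc(OCc9ccccc9)c(OCc9ccccc9)c1 | intermediate

27 | 5-benzyloxy-2-{[(2S,3S)-3-(3,4-bis(benzyloxy)phenyl)oxiran-2-yl]methyl}-4-(perbenzylated top–middle dimer-4β-yl)-3-(triisopropylsilyloxy)phenol | O=C(c7cc(OCc9ccccc9)c(OCc9ccccc9)c(OCc9ccccc9)c7)O[C@@H]1[C@@H](c2c(OCc9ccccc9)cc(OCc9ccccc9)c3c2O[C@H](c2ccc(OCc9ccccc9)c(OCc9ccccc9)c2)[C@H](OC(=O)c7cc(OCc9ccccc9)c(OCc9ccccc9)c(OCc9ccccc9)c7)[C@H]3c4c(OCc9ccccc9)cc(O)c(c4O[Si](C(C)C)(C(C)C)C(C)C)C[C@@H]5O[C@H]5c5ccc(OCc9ccccc9)c(OCc9ccccc9)c5)c2c(OCc9ccccc9)cc(OCc9ccccc9)cc2O[C@@H]1c1ccc(OCc9ccccc9)c(OCc9ccccc9)c1 | intermediate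

28 | protected trimer: bottom catechin unit 5-O-triisopropylsilyl, 7,3',4'-tri-O-benzyl, free 3-OH | O=C(c7cc(OCc9ccccc9)c(OCc9ccccc9)c(OCc9ccccc9)c7)O[C@@H]1[C@@H](c2c(OCc9ccccc9)cc(OCc9ccccc9)c3c2O[C@H](c2ccc(OCc9ccccc9)c(OCc9ccccc9)c2)[C@H](OC(=O)c7cc(OCc9ccccc9)c(OCc9ccccc9)c(OCc9ccccc9)c7)[C@H]3c4c(OCc9ccccc9)cc5c(c4O[Si](C(C)C)(C(C)C)C(C)C)C[C@H](O)[C@@H](c4ccc(OCc9ccccc9)c(OCc9ccccc9)c4)O5)c2c(OCc9ccccc9)cc(OCc9ccccc9)cc2O[C@@H]1c1ccc(OCc9ccccc9)c(OCc9ccccc9)c1 | intermediate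

29 | heptadeca-O-benzyl trimer with free bottom 5-OH and 3-OH | O=C(c7cc(OCc9ccccc9)c(OCc9ccccc9)c(OCc9ccccc9)c7)O[C@@H]1[C@@H](c2c(OCc9ccccc9)cc(OCc9ccccc9)c3c2O[C@H](c2ccc(OCc9ccccc9)c(OCc9ccccc9)c2)[C@H](OC(=O)c7cc(OCc9ccccc9)c(OCc9ccccc9)c(OCc9ccccc9)c7)[C@H]3c4c(OCc9ccccc9)cc5c(c4O)C[C@H](O)[C@@H](c4ccc(OCc9ccccc9)c(OCc9ccccc9)c4)O5)c2c(OCc9ccccc9)cc(OCc9ccccc9)cc2O[C@@H]1c1ccc(OCc9ccccc9)c(OCc9ccccc9)c1 | intermediate

30 | CNP0154615.1, epicatechin 3-O-gallate-(4β→8)-epicatechin 3-O-gallate-(4β→6)-catechin | O=C(O[C@@H]1[C@@H](c2c(O)cc(O)c3c2O[C@H](c2ccc(O)c(O)c2)[C@H](OC(=O)c2cc(O)c(O)c(O)c2)[C@H]3c2c(O)cc3c(c2O)C[C@H](O)[C@@H](c2ccc(O)c(O)c2)O3)c2c(O)cc(O)cc2O[C@@H]1c1ccc(O)c(O)c1)c1cc(O)c(O)c(O)c1 | target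

**Step count and risks**

Total: 17 steps. Longest linear sequence: 11 steps (1–5, 7, 8, 14–17); the alkyne branch (9–13) and the stannane (6) are convergent.

Steps most likely to fail:

1. Step 7 (proposed new method). The stannyl ynol ether may be protodestannylated before it meets the cation. The cation may instead eliminate to the flav-3-ene or be captured reversibly at oxygen. The product ynol ether may also be alkylated a second time. The fallback sets out from 7 and returns at 14, bypassing 13. Compound 7 is ionised with Sc(OTf)3 in CH2Cl2/MeCN in the presence of cyclobutane-1,3-dione (reacting as 3-hydroxycyclobut-2-enone). This is the Lewis-acid C-alkylation of a cyclic 1,3-dione by a benzylic cation, as used with 1,3-diketones and phloroglucinol, again anti to the participating 3-O-galloyl group. It should give 3-hydroxy-2-(perbenzylated top–middle dimer-4β-yl)cyclobut-2-en-1-one F1. This vinylogous acid is O-benzylated with benzyl 2,2,2-trichloroacetimidate (the symmetry of the dione makes the site of O-alkylation irrelevant) to give 14.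

2. Step 14. The crowded vinylketene may revert or dimerise faster than it adds the alkyne, or the second ring opening may need temperatures at which the epoxide isomerises or the silyl group migrates. The fallback sets out from 7 and returns at 30, forming the 4→6 bond by a halogen-capping coupling instead of building ring A. Commercial (+)-catechin is benzylated (BnBr, K2CO3, DMF) to 5,7,3',4'-tetra-O-benzyl-(+)-catechin F2. F2 is brominated at its most nucleophilic position (N-bromosuccinimide, CH2Cl2, −78 °C) to 8-bromo-5,7,3',4'-tetra-O-benzyl-(+)-catechin F3. Me3SiOTf-mediated coupling of 7 with F3 at −78 °C, with C8 blocked, should direct the 4β attack to C6 and give the 8-bromo protected trimer F4. Hydrogenolysis (H2, Pd(OH)2/C, Et3N, THF/MeOH) removes the eighteen benzyl groups and the bromine to give 30.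

3. Step 8. Cycloaddition at the hindered alkyne carbon may be slow, so that ketene dimerisation and the sigmatropic rearrangement of the benzyl ynol ether take over. The fallback sets out from 13 and returns at 14. The far more electrophilic dichloroketene (Cl3CCOCl, Zn/Cu couple, Et2O, 0 °C) is used in the same regiochemical sense to give 3-benzyloxy-4,4-dichloro-2-(perbenzylated top–middle dimer-4β-yl)cyclobut-2-en-1-one F5. Reductive dechlorination (Zn, AcOH, TMEDA, EtOH, rt) then gives 14.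

**Further compounds**

F1 | step 7 | 3-hydroxy-2-(perbenzylated top–middle dimer-4β-yl)cyclobut-2-en-1-one | O=C(c7cc(OCc9ccccc9)c(OCc9ccccc9)c(OCc9ccccc9)c7)O[C@@H]1[C@@H](c2c(OCc9ccccc9)cc(OCc9ccccc9)c3c2O[C@H](c2ccc(OCc9ccccc9)c(OCc9ccccc9)c2)[C@H](OC(=O)c7cc(OCc9ccccc9)c(OCc9ccccc9)c(OCc9ccccc9)c7)[C@H]3C4=C(O)CC4=O)c2c(OCc9ccccc9)cc(OCc9ccccc9)cc2O[C@@H]1c1ccc(OCc9ccccc9)c(OCc9ccccc9)c1

F2 | step 14 | 5,7,3',4'-tetra-O-benzyl-(+)-catechin | O[C@H]1Cc2c(OCc9ccccc9)cc(OCc9ccccc9)cc2O[C@@H]1c1ccc(OCc9ccccc9)c(OCc9ccccc9)c1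

F3 | step 14 | 8-bromo-5,7,3',4'-tetra-O-benzyl-(+)-catechin | O[C@H]1Cc2c(OCc9ccccc9)cc(OCc9ccccc9)c(Br)c2O[C@@H]1c1ccc(OCc9ccccc9)c(OCc9ccccc9)c1

F4 | step 14 | perbenzylated top–middle dimer-(4β→6)-8-bromo-5,7,3',4'-tetra-O-benzylcatechin | O=C(c7cc(OCc9ccccc9)c(OCc9ccccc9)c(OCc9ccccc9)c7)O[C@@H]1[C@@H](c2c(OCc9ccccc9)cc(OCc9ccccc9)c3c2O[C@H](c2ccc(OCc9ccccc9)c(OCc9ccccc9)c2)[C@H](OC(=O)c7cc(OCc9ccccc9)c(OCc9ccccc9)c(OCc9ccccc9)c7)[C@H]3c4c(OCc9ccccc9)c(Br)c5c(c4OCc9ccccc9)C[C@H](O)[C@@H](c4ccc(OCc9ccccc9)c(OCc9ccccc9)c4)O5)c2c(OCc9ccccc9)cc(OCc9ccccc9)cc2O[C@@H]1c1ccc(OCc9ccccc9)c(OCc9ccccc9)c1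

F5 | step 8 | 3-benzyloxy-4,4-dichloro-2-(perbenzylated top–middle dimer-4β-yl)cyclobut-2-en-1-one | O=C(c7cc(OCc9ccccc9)c(OCc9ccccc9)c(OCc9ccccc9)c7)O[C@@H]1[C@@H](c2c(OCc9ccccc9)cc(OCc9ccccc9)c3c2O[C@H](c2ccc(OCc9ccccc9)c(OCc9ccccc9)c2)[C@H](OC(=O)c7cc(OCc9ccccc9)c(OCc9ccccc9)c(OCc9ccccc9)c7)[C@H]3C4=C(OCc9ccccc9)C(Cl)(Cl)C4=O)c2c(OCc9ccccc9)cc(OCc9ccccc9)cc2O[C@@H]1c1ccc(OCc9ccccc9)c(OCc9ccccc9)c1
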